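A direct plan would (rings lettered A to D from the phloroglucinol end) make the D–C ether by Ullmann coupling, convert it into boronic acid A2 and join it by Chan–Lam coupling to the ring B phenol A1, giving aldehyde A3. Dakin oxidation would free the hydroxyl that is to carry ring A, and ring A would be grown on it by O-alkylation, extension to dioxo ester A4 and Claisen closure, before global demethylation.
Its weakest steps would be: (a) the Chan–Lam union of A1 (two ortho methoxy groups, para formyl) with electron-rich A2, where protodeboronation would compete; (b) the Claisen closure of A4, which would need a carbanion on the aryloxy-bearing carbon and would have to outrun pyrone formation; (c) the three steps spent on the ring A chain, which would add length but only one ring.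

The new route cuts the A–O–B ether on the ring B side and treats ring B as its dearomatised para-quinone monoketal. Ring B is the only ring in which the aryloxy carbon (B-C1) has an oxygenated neighbour (B-C2) lying para to another oxygen (B-C5): with B-C2 as ketal and B-C5 as carbonyl, B-C1 becomes the only electrophilic CH. In one operation the hindered ring A phenol adds there through oxygen and ring B re-aromatises, completing the four-ring skeleton. Ring A is bought, not built; no boronic acid, no coupling beside three ortho oxygens and no Claisen closure remain. Rings B, C and D are joined beforehand by SNAr and one Ullmann coupling.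

Key step: step 5

Remarks: B-C1 is the ring B carbon bonded to the oxygen of ring A, B-C4 the one bonded to the oxygen of ring C. The target has no stereocentre. Assumption: the dimethoxyhydroquinone, the fluoro aldehyde and the ring A phenol used below are taken as catalogue compounds; the hydroquinone is air-sensitive in base and is handled under argon.

Step 1
Reactants: 1 2,6-dimethoxybenzene-1,4-diol; 2 2-fluoro-3,4-dimethoxybenzaldehyde
Product: 3 2-(4-hydroxy-3,5-dimethoxyphenoxy)-3,4-dimethoxybenzaldehyde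
Conditions: 1 (1.3 equiv), K2CO3 (2 equiv), degassed DMF, 110 °C, Ar
Reagents that add atoms: none
Why: Nucleophilic aromatic substitution (SNAr) of a fluoride activated by the ortho formyl group; of the two hydroxyls of 1 only the C4–OH with two ortho hydrogens should reach the fluorine-bearing carbon wedged between CHO and OMe, so the C1–OH flanked by two methoxy groups should stay free for step 2.

Step 2
Reactants: 3 2-(4-hydroxy-3,5-dimethoxyphenoxy)-3,4-dimethoxybenzaldehyde; 4 5-iodo-1,2,3-trimethoxybenzene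
Product: 5 2-[3,5-dimethoxy-4-(3,4,5-trimethoxyphenoxy)phenoxy]-3,4-dimethoxybenzaldehyde
Conditions: 4 (1.5 equiv), CuI (10 mol %), picolinic acid (20 mol %), K3PO4 (2 equiv), DMSO, 90 °C, Ar
Reagents that add atoms: none
Why: Ligand-accelerated Ullmann diaryl ether synthesis, which accepts phenols with two ortho substituents and electron-rich aryl iodides, while the non-enolisable aldehyde should tolerate phosphate in DMSO.

Step 3
Reactants: 5 2-[3,5-dimethoxy-4-(3,4,5-trimethoxyphenoxy)phenoxy]-3,4-dimethoxybenzaldehyde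
Product: 7 2-[3,5-dimethoxy-4-(3,4,5-trimethoxyphenoxy)phenoxy]-3,4-dimethoxyphenol, via aryl formate 6 (not isolated)
Conditions: mCPBA (1.3 equiv), CH2Cl2, 0 °C to rt; aq. Na2S2O3/NaHCO3 wash; then Et3N (cat.), MeOH, rt
Reagents that add atoms: mCPBA, OOC(=O)c1cccc(Cl)c1
Why: Baeyer–Villiger (Dakin-type) oxidation in which the aryl group, made electron-rich by its ortho aryloxy and para methoxy substituents, migrates in preference to hydrogen; the formate is methanolysed only after the peracid is destroyed, so the free para-methoxyphenol never meets the oxidant.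

Step 4
Reactants: 7 2-[3,5-dimethoxy-4-(3,4,5-trimethoxyphenoxy)phenoxy]-3,4-dimethoxyphenol
Product: 8 2-[3,5-dimethoxy-4-(3,4,5-trimethoxyphenoxy)phenoxy]-3,4,4-trimethoxycyclohexa-2,5-dien-1-one
Conditions: PhI(OAc)2 (1.1 equiv), MeOH, 0 °C; NaHCO3 work-up
Reagents that add atoms: methanol, CO
Why: Oxidative dearomatisation of a para-methoxyphenol by a hypervalent iodine reagent to the para-quinone monoketal: ligand exchange at iodine needs the free OH, so rings C and D should not be touched, methanol captures the methoxy-stabilised para carbon, and no stereocentre arises because the ketal carbon carries two methoxy groups.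

Step 5
Reactants: 8 2-[3,5-dimethoxy-4-(3,4,5-trimethoxyphenoxy)phenoxy]-3,4,4-trimethoxycyclohexa-2,5-dien-1-one; 9 2,4,6-trimethoxyphenol
Product: 11 2-[3,5-dimethoxy-4-(3,4,5-trimethoxyphenoxy)phenoxy]-3,4-dimethoxy-5-(2,4,6-trimethoxyphenoxy)phenol, via oxa-Michael adduct 10 (not isolated)
Conditions: 9 (3 equiv), KOt-Bu (0.2 equiv), 18-crown-6 (0.2 equiv), THF, 0 °C to rt, Ar; then Amberlyst 15 (H+ form), 0 °C to rt
Reagents that add atoms: none
Why: Proposed new method: catalytic potassium 2,4,6-trimethoxyphenoxide, whose ortho and para carbons all carry methoxy groups so that only its oxygen can form a lasting bond, should add reversibly to C5 of dienone 8 (the future B-C1), the enolate being protonated by excess 9 to give 10 and return the phenoxide; the acid resin then ionises the ketal at C4 to an oxocarbenium ion, H-5 is lost, and tautomerisation to phenol 11 with release of methanol makes the sequence irreversible. The closest known reactions are the base-mediated conjugate additions of thiolates, alkoxides and malonates to para-quinone monoketals followed by acid-induced aromatisation to 3-substituted 4-methoxyphenols, and the addition–elimination of phenoxides to halogenated quinones and quinone ketals. No ring is closed; ring B, dearomatised in step 4, is only re-aromatised. The one new stereocentre, C5 of 10, forms as a racemate and is destroyed on aromatisation. The step needs attack at C5 rather than C3 or C6: under basic conditions the carbonyl and not the ketal is the acceptor, C3 is a methoxy-bearing vinylogous ester carbon, and the second quinone carbonyl that would direct a nucleophile to C6 is masked as the ketal, so C5 is the only electrophilic CH. The oxygen of 9 thus reaches the carbon next to B-C2 without a metal having to work between three ortho oxygens.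

Step 6
Reactants: 11 2-[3,5-dimethoxy-4-(3,4,5-trimethoxyphenoxy)phenoxy]-3,4-dimethoxy-5-(2,4,6-trimethoxyphenoxy)phenol
Product: 12 2-{4-[3,5-dihydroxy-4-(3,4,5-trihydroxyphenoxy)phenoxy]-2,3,5-trihydroxyphenoxy}benzene-1,3,5-triol (CNP0018315.0)
Conditions: BBr3 (22 equiv), CH2Cl2, −78 °C to rt, Ar; degassed water, 0 °C
Reagents that add atoms: none
Why: Lewis-acid ether cleavage in which bromide attacks the O-methyl carbon of each of the ten aryl methyl ether–borane adducts (SN2), whereas the three diaryl ether oxygens offer no sp3 carbon and should survive; the free hydroxyl of 11 is carried as its borate.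

Compound list
1 | 2,6-dimethoxybenzene-1,4-diol | COc1cc(O)cc(OC)c1O | starting material
2 | 2-fluoro-3,4-dimethoxybenzaldehyde | O=Cc1ccc(OC)c(OC)c1F | starting material
3 | 2-(4-hydroxy-3,5-dimethoxyphenoxy)-3,4-dimethoxybenzaldehyde | O=Cc1ccc(OC)c(OC)c1Oc1cc(OC)c(O)c(OC)c1 | intermediate
4 | 5-iodo-1,2,3-trimethoxybenzene | COc1cc(I)cc(OC)c1OC | starting material
5 | 2-[3,5-dimethoxy-4-(3,4,5-trimethoxyphenoxy)phenoxy]-3,4-dimethoxybenzaldehyde | O=Cc1ccc(OC)c(OC)c1Oc1cc(OC)c(Oc2cc(OC)c(OC)c(OC)c2)c(OC)c1 | intermediate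
6 | 2-[3,5-dimethoxy-4-(3,4,5-trimethoxyphenoxy)phenoxy]-3,4-dimethoxyphenyl formate | O=COc1ccc(OC)c(OC)c1Oc1cc(OC)c(Oc2cc(OC)c(OC)c(OC)c2)c(OC)c1 | intermediate (not isolated)
7 | 2-[3,5-dimethoxy-4-(3,4,5-trimethoxyphenoxy)phenoxy]-3,4-dimethoxyphenol | Oc1ccc(OC)c(OC)c1Oc1cc(OC)c(Oc2cc(OC)c(OC)c(OC)c2)c(OC)c1 | intermediate
8 | 2-[3,5-dimethoxy-4-(3,4,5-trimethoxyphenoxy)phenoxy]-3,4,4-trimethoxycyclohexa-2,5-dien-1-one | O=C1C=CC(OC)(OC)C(OC)=C1Oc1cc(OC)c(Oc2cc(OC)c(OC)c(OC)c2)c(OC)c1 | intermediate
9 | 2,4,6-trimethoxyphenol | COc1cc(OC)c(O)c(OC)c1 | starting material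
10 | racemic 2-[3,5-dimethoxy-4-(3,4,5-trimethoxyphenoxy)phenoxy]-3,4,4-trimethoxy-5-(2,4,6-trimethoxyphenoxy)cyclohex-2-en-1-one | O=C1CC(Oc2c(OC)cc(OC)cc2OC)C(OC)(OC)C(OC)=C1Oc1cc(OC)c(Oc2cc(OC)c(OC)c(OC)c2)c(OC)c1 | intermediate (not isolated)
11 | 2-[3,5-dimethoxy-4-(3,4,5-trimethoxyphenoxy)phenoxy]-3,4-dimethoxy-5-(2,4,6-trimethoxyphenoxy)phenol | Oc1cc(Oc2c(OC)cc(OC)cc2OC)c(OC)c(OC)c1Oc1cc(OC)c(Oc2cc(OC)c(OC)c(OC)c2)c(OC)c1 | intermediate
12 | 2-{4-[3,5-dihydroxy-4-(3,4,5-trihydroxyphenoxy)phenoxy]-2,3,5-trihydroxyphenoxy}benzene-1,3,5-triol (CNP0018315.0) | Oc1cc(O)c(Oc2cc(O)c(Oc3cc(O)c(Oc4cc(O)c(O)c(O)c4)c(O)c3)c(O)c2O)c(O)c1 | target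

Total step count: 6. Longest linear sequence: 6 steps (from 1 and 2 to 12).

Steps most likely to fail

Step 5. The addition may not go forward: the equilibrium between 8, 9 and the crowded adduct 10 may lie on the side of the components, 10 may revert before its ketal ionises, or the acid may ionise the ketal of unreacted 8 and steer 9 to C6 or to carbon attack. The fallback uses only known reactions, sets out from 2 and comes back at 11. Aldehyde 2 would be brominated (NBS, MeCN) at C5, the position para to fluorine and ortho to the 4-methoxy group, to give 5-bromo-2-fluoro-3,4-dimethoxybenzaldehyde F1. SNAr with 1 as in step 1 would give 5-bromo-2-(4-hydroxy-3,5-dimethoxyphenoxy)-3,4-dimethoxybenzaldehyde F2. Ullmann coupling with iodide 4 as in step 2, where the iodide should react before the ortho-substituted bromide, would give 5-bromo-2-[3,5-dimethoxy-4-(3,4,5-trimethoxyphenoxy)phenoxy]-3,4-dimethoxybenzaldehyde F3. A second Ullmann coupling at the bromide with 9 (CuI, picolinic acid, K3PO4, DMSO, 110 °C) would give 2-[3,5-dimethoxy-4-(3,4,5-trimethoxyphenoxy)phenoxy]-3,4-dimethoxy-5-(2,4,6-trimethoxyphenoxy)benzaldehyde F4. Baeyer–Villiger oxidation as in step 3, through 2-[3,5-dimethoxy-4-(3,4,5-trimethoxyphenoxy)phenoxy]-3,4-dimethoxy-5-(2,4,6-trimethoxyphenoxy)phenyl formate F5, and methanolysis would then deliver 11.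

Step 1. Site selectivity between the two hydroxyls of 1 may be lost, the hydroquinone may be oxidised to the quinone under base, or substitution at the fluoride, deactivated by the para methoxy group, may be too slow. The fallback sets out from 4 and comes back at 5; it installs ring D first on a ring C unit whose second oxygen is masked as a formyl group. Ullmann coupling of 4 with commercial syringaldehyde (4-hydroxy-3,5-dimethoxybenzaldehyde; CuI, picolinic acid, K3PO4, DMSO, 100 °C) would give 3,5-dimethoxy-4-(3,4,5-trimethoxyphenoxy)benzaldehyde F6. Baeyer–Villiger oxidation through 3,5-dimethoxy-4-(3,4,5-trimethoxyphenoxy)phenyl formate F7 and methanolysis would give 3,5-dimethoxy-4-(3,4,5-trimethoxyphenoxy)phenol F8, a single unhindered phenol, which would displace the fluoride of 2 (K2CO3, DMF, 110 °C) to give 5.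

Step 6. Cleavage of ten methyl ethers may stop short, and the free undecaphenol may darken by air oxidation during isolation. The fallback sets out from 11 and comes back at 12. The crude demethylation product would be acetylated at once (Ac2O, pyridine, DMAP) to the undecaacetate 2-{4-[3,5-diacetoxy-4-(3,4,5-triacetoxyphenoxy)phenoxy]-2,3,5-triacetoxyphenoxy}benzene-1,3,5-triyl triacetate F9. This is stable to air, can be chromatographed and separated from partly methylated material (which can be returned to BBr3), and would be deacetylated last with HCl in degassed MeOH under argon to give 12.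

Further compounds
F1 | step 5 | 5-bromo-2-fluoro-3,4-dimethoxybenzaldehyde | O=Cc1cc(Br)c(OC)c(OC)c1F
F2 | step 5 | 5-bromo-2-(4-hydroxy-3,5-dimethoxyphenoxy)-3,4-dimethoxybenzaldehyde | O=Cc1cc(Br)c(OC)c(OC)c1Oc1cc(OC)c(O)c(OC)c1
F3 | step 5 | 5-bromo-2-[3,5-dimethoxy-4-(3,4,5-trimethoxyphenoxy)phenoxy]-3,4-dimethoxybenzaldehyde | O=Cc1cc(Br)c(OC)c(OC)c1Oc1cc(OC)c(Oc2cc(OC)c(OC)c(OC)c2)c(OC)c1
F4 | step 5 | 2-[3,5-dimethoxy-4-(3,4,5-trimethoxyphenoxy)phenoxy]-3,4-dimethoxy-5-(2,4,6-trimethoxyphenoxy)benzaldehyde | O=Cc1cc(Oc2c(OC)cc(OC)cc2OC)c(OC)c(OC)c1Oc1cc(OC)c(Oc2cc(OC)c(OC)c(OC)c2)c(OC)c1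
F5 | step 5 | 2-[3,5-dimethoxy-4-(3,4,5-trimethoxyphenoxy)phenoxy]-3,4-dimethoxy-5-(2,4,6-trimethoxyphenoxy)phenyl formate | O=COc1cc(Oc2c(OC)cc(OC)cc2OC)c(OC)c(OC)c1Oc1cc(OC)c(Oc2cc(OC)c(OC)c(OC)c2)c(OC)c1
F6 | step 1 | 3,5-dimethoxy-4-(3,4,5-trimethoxyphenoxy)benzaldehyde | O=Cc1cc(OC)c(Oc2cc(OC)c(OC)c(OC)c2)c(OC)c1
F7 | step 1 | 3,5-dimethoxy-4-(3,4,5-trimethoxyphenoxy)phenyl formate | O=COc1cc(OC)c(Oc2cc(OC)c(OC)c(OC)c2)c(OC)c1
F8 | step 1 | 3,5-dimethoxy-4-(3,4,5-trimethoxyphenoxy)phenol | Oc1cc(OC)c(Oc2cc(OC)c(OC)c(OC)c2)c(OC)c1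
F9 | step 6 | 2-{4-[3,5-diacetoxy-4-(3,4,5-triacetoxyphenoxy)phenoxy]-2,3,5-triacetoxyphenoxy}benzene-1,3,5-triyl triacetate | CC(=O)Oc1cc(OC(C)=O)c(Oc2cc(OC(C)=O)c(Oc3cc(OC(C)=O)c(Oc4cc(OC(C)=O)c(OC(C)=O)c(OC(C)=O)c4)c(OC(C)=O)c3)c(OC(C)=O)c2OC(C)=O)c(OC(C)=O)c1
A1 | direct plan | 4-hydroxy-2,3,5-trimethoxybenzaldehyde | O=Cc1cc(OC)c(O)c(OC)c1OC
A2 | direct plan | [3,5-dimethoxy-4-(3,4,5-trimethoxyphenoxy)phenyl]boronic acid | OB(O)c1cc(OC)c(Oc2cc(OC)c(OC)c(OC)c2)c(OC)c1
A3 | direct plan | 4-[3,5-dimethoxy-4-(3,4,5-trimethoxyphenoxy)phenoxy]-2,3,5-trimethoxybenzaldehyde | O=Cc1cc(OC)c(Oc2cc(OC)c(Oc3cc(OC)c(OC)c(OC)c3)c(OC)c2)c(OC)c1OC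
A4 | direct plan | methyl 6-{4-[3,5-dimethoxy-4-(3,4,5-trimethoxyphenoxy)phenoxy]-2,3,5-trimethoxyphenoxy}-3,5-dioxohexanoate | COC(=O)CC(=O)CC(=O)COc1cc(OC)c(Oc2cc(OC)c(Oc3cc(OC)c(OC)c(OC)c3)c(OC)c2)c(OC)c1OC
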